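**Plan**
- Retrosynthesis: the O9 acetate and C14 aldehyde adjustments come off first. Ring B (γ-lactone, C12–O6) and ring A (ten-membered carbocycle, C5–C6) are then opened together to an acyclic iodo-aldehyde ester. Last, the O8 ester, the C7–C8 bond (allylation) and the C1=C10 olefin (cross-metathesis) are cut.
- Enabling feature: C6 is both the carbinol carbon of ring B and the allylic carbon next to the ring-cis C4=C5 olefin. A (Z)-C5 alkenylmetal adding to a C6 aldehyde closes ring A and leaves the C6 alkoxide five atoms from the C12 ester, so ring B closes in the same operation. The two ring-cis trisubstituted olefins (C1=C10, C4=C5) fold the C1–C5 tether towards C6.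
- Forward: fragment A (C1–C5, C15) plus a glycerate-derived acrylate (C8–C10, C14) give the C8 aldehyde; an indium allylation adds C6, C7 and C11–C13; O8 is acylated; the C6 aldehyde is freed; the Ni/Cr ring closure with lactonisation follows; O9/C14 end-game.
- Stereochemistry: C9 from methyl (S)-glycerate acetonide; C8 and C7 from one Felkin–Anh, chair-controlled allylation; C6 from the ring closure under C7/C8 control; C2' from (S)-2-hydroxy-2-methylbutanoic acid; 4Z from syn-carbocupration; C1=C10 geometry from the metathesis.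

Key step: step 17

Remark: locants follow germacrane numbering (C1–C10 carbocycle, C11–C13 lactone carbons on C7, C14 on C10, C15 on C4), and compounds 1, 2, 6, 16, 17 and 22 are taken as purchased.

**Route**

Step 1
Reactants: 1 but-3-enylmagnesium bromide; 2 propyne
Product: 5 (1Z)-1-iodo-2-methylhexa-1,5-diene (fragment A), via but-3-enylcopper 3 (not isolated), via alkenylcopper 4 (not isolated)
Conditions: CuBr·SMe2 (1 equiv), Et2O/Me2S, −45 °C; 2, −25 °C; I2, −60 → 0 °C
Reagents that add atoms: iodine, [I][I]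
Why: Normant syn-carbocupration of propyne places copper cis to the butenyl chain and iodinolysis with retention should give the (Z)-iodoalkene that maps onto C3–C4(C15)=C5.

Step 2
Reactants: 6 methyl (4S)-2,2-dimethyl-1,3-dioxolane-4-carboxylate
Product: 8 (4R)-4-ethynyl-2,2-dimethyl-1,3-dioxolane, via aldehyde 7 (not isolated)
Conditions: DIBAL-H, CH2Cl2, −78 °C; then MeOH, K2CO3, dimethyl (1-diazo-2-oxopropyl)phosphonate, −78 °C → rt
Reagents that add atoms: dimethyl (1-diazo-2-oxopropyl)phosphonate, CC(=O)C(=[N+]=[N-])P(=O)(OC)OC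
Why: Half-reduction of the ester followed in the same flask by Ohira–Bestmann (Seyferth–Gilbert) homologation should give the terminal alkyne with the glycerate centre (the future C9) retained.

Step 3
Reactants: 8 (4R)-4-ethynyl-2,2-dimethyl-1,3-dioxolane
Product: 9 methyl 2-[(4R)-2,2-dimethyl-1,3-dioxolan-4-yl]prop-2-enoate
Conditions: Pd(OAc)2 (1 mol%), 2-(diphenylphosphino)pyridine (10 mol%), MeSO3H (5 mol%), CO (10 bar), MeOH (5 equiv), CH2Cl2, 45 °C
Reagents that add atoms: carbon monoxide, [C-]#[O+]; methanol, CO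
Why: Branched-selective (Markovnikov) palladium/2-pyridylphosphine-catalysed hydromethoxycarbonylation of a terminal alkyne should give the 2-substituted acrylate, the acid co-catalyst being kept below the phosphine loading to spare the acetonide.

Step 4
Reactants: 9 methyl 2-[(4R)-2,2-dimethyl-1,3-dioxolan-4-yl]prop-2-enoate; 5 (1Z)-1-iodo-2-methylhexa-1,5-diene
Product: 10 methyl (2E,6Z)-2-[(4R)-2,2-dimethyl-1,3-dioxolan-4-yl]-7-iodo-6-methylhepta-2,6-dienoate
Conditions: second-generation Hoveyda–Grubbs catalyst (5 mol%), 5 (3 equiv), CH2Cl2, 40 °C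
Reagents that add atoms: none
Why: Olefin cross-metathesis of a 2-substituted acrylate with a terminal olefin should, as with methacrylates, place the chain trans to the ester, which is the C1=C10 geometry of the target (C2 cis to C9), while the trisubstituted iodoalkene is inert to the ruthenium carbene.

Step 5
Reactants: 10 enoate
Product: 11 (2Z,6Z)-2-[(4R)-2,2-dimethyl-1,3-dioxolan-4-yl]-7-iodo-6-methylhepta-2,6-dien-1-ol
Conditions: DIBAL-H (2.5 equiv), CH2Cl2, −78 °C; aqueous potassium sodium tartrate
Reagents that add atoms: none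
Why: 1,2-Reduction of the enoate with DIBAL-H should give the C14 allylic alcohol without touching the iodoalkene or the acetonide.

Step 6
Reactants: 11 allylic alcohol
Product: 12 tert-butyl{[(2Z,6Z)-2-[(4R)-2,2-dimethyl-1,3-dioxolan-4-yl]-7-iodo-6-methylhepta-2,6-dien-1-yl]oxy}diphenylsilane
Conditions: TBDPSCl, imidazole, DMF, 0 °C → rt
Reagents that add atoms: tert-butyl(chloro)diphenylsilane, CC(C)(C)[Si](Cl)(c1ccccc1)c1ccccc1
Why: Standard silylation of the primary allylic alcohol installs an O14 protecting group that outlasts every step up to the ring closure.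

Step 7
Reactants: 12 silyl ether acetonide
Product: 13 (2R,3Z,7Z)-3-{[tert-butyl(diphenyl)silyl]oxymethyl}-8-iodo-7-methylocta-3,7-diene-1,2-diol
Conditions: AcOH/H2O (4:1), 40 °C
Reagents that add atoms: none
Why: Acid hydrolysis of the terminal acetonide should free the C8/C9 diol while the TBDPS ether and both olefins tolerate aqueous acetic acid.

Step 8
Reactants: 13 diol
Product: 14 (2R,3Z,7Z)-3-{[tert-butyl(diphenyl)silyl]oxymethyl}-8-iodo-7-methyl-1,2-bis(triethylsilyloxy)octa-3,7-diene
Conditions: TESOTf (2.5 equiv), 2,6-lutidine, CH2Cl2, −78 °C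
Reagents that add atoms: triethylsilyl trifluoromethanesulfonate, CC[Si](CC)(CC)OS(=O)(=O)C(F)(F)F
Why: Exhaustive silylation with the silyl triflate gives the bis-TES ether, whose primary and secondary silyl groups are told apart in the next step.

Step 9
Reactants: 14 bis-TES ether
Product: 15 (2R,3Z,7Z)-3-{[tert-butyl(diphenyl)silyl]oxymethyl}-8-iodo-7-methyl-2-(triethylsilyloxy)octa-3,7-dienal
Conditions: (COCl)2, DMSO, CH2Cl2, −78 → −30 °C; Et3N, −78 → 0 °C; used at once
Reagents that add atoms: none
Why: Swern conditions oxidise a primary triethylsilyl ether directly to the aldehyde while the secondary TES and the TBDPS ethers persist, so the C8 aldehyde with its O9 silyl group appears without a free diol stage.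

Step 10
Reactants: 16 2-[(4-methoxyphenyl)methoxy]acetaldehyde; 17 methyl acrylate
Product: 18 methyl 3-hydroxy-4-[(4-methoxyphenyl)methoxy]-2-methylidenebutanoate (racemic)
Conditions: DABCO (1 equiv), 1,4-dioxane/H2O (1:1), rt
Reagents that add atoms: none
Why: Morita–Baylis–Hillman reaction of an α-alkoxy aldehyde with an acrylate assembles C6, C7 and C11–C13, and the racemic carbinol centre is erased in the next step.

Step 11
Reactants: 18 Morita–Baylis–Hillman alcohol
Product: 19 methyl (2Z)-2-(bromomethyl)-4-[(4-methoxyphenyl)methoxy]but-2-enoate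
Conditions: NBS, Me2S, CH2Cl2, 0 °C → rt
Reagents that add atoms: N-bromosuccinimide, O=C1CCC(=O)N1Br
Why: Bromosulfonium activation with SN2' delivery of bromide (Corey–Kim-type conditions) should give the rearranged allylic bromide as the thermodynamic isomer with the CH2OPMB group trans to the ester.

Step 12
Reactants: 15 C8 aldehyde; 19 allylic bromide
Product: 21 methyl (3S,4S,5R,6Z,10Z)-6-{[tert-butyl(diphenyl)silyl]oxymethyl}-4-hydroxy-11-iodo-3-{[(4-methoxyphenyl)methoxy]methyl}-10-methyl-2-methylidene-5-(triethylsilyloxy)undeca-6,10-dienoate, via allylindium dibromide 20 (not isolated)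
Conditions: indium powder, 19 (2 equiv), THF/H2O (1:1), 0 °C → rt
Reagents that add atoms: none
Why: In this indium-mediated Barbier 2-(alkoxycarbonyl)allylation, γ-attack of the (Z)-allylindium through a chair transition state should set C7 with C6 syn to the new O8 hydroxyl, and Felkin–Anh addition anti to the O9 silyloxy group should set C8 anti to C9, the iodoalkene being inert to indium and the hindered hydroxy ester not lactonising.

Step 13
Reactants: 22 (2S)-2-hydroxy-2-methylbutanoic acid
Product: 23 (2S)-2-acetoxy-2-methylbutanoic acid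
Conditions: AcCl (neat), 50 °C; then H2O
Reagents that add atoms: acetyl chloride, CC(=O)Cl
Why: Acetylation of the tertiary α-hydroxy acid with neat acetyl chloride is standard, and the fully substituted C2' centre cannot epimerise.

Step 14
Reactants: 23 (2S)-2-acetoxy-2-methylbutanoic acid; 21 C8 alcohol
Product: 25 O8 ester (PMB ether), via acid chloride 24 (not isolated)
Conditions: (COCl)2, DMF (cat.), CH2Cl2, 0 °C → rt, evaporate; then 21, pyridine, DMAP (cat.), CH2Cl2, 0 °C → rt
Reagents that add atoms: none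
Why: Acid chloride formation and DMAP-catalysed acylation of the C8 hydroxyl install the side chain early, which blocks 12,8-lactonisation and tells O8 apart from O9.

Step 15
Reactants: 25 O8 ester (PMB ether)
Product: 26 C6 primary alcohol
Conditions: DDQ, CH2Cl2/aqueous pH 7 buffer (NaH2PO4/Na2HPO4) (10:1), 0 °C; crude product carried on at once
Reagents that add atoms: none
Why: Oxidative PMB cleavage with DDQ under buffered conditions leaves the silyl ethers, esters, acrylate and iodoalkene untouched, and the γ-hydroxy ester is not stored so that it cannot lactonise prematurely.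

Step 16
Reactants: 26 C6 primary alcohol
Product: 27 C6 aldehyde
Conditions: Dess–Martin periodinane, NaHCO3, CH2Cl2, 0 °C; used at once
Reagents that add atoms: none
Why: Buffered Dess–Martin oxidation gives the aldehyde under non-basic conditions, so the C7 centre should not epimerise and the C11=C13 olefin should not move into conjugation.

Step 17
Reactants: 27 C6 aldehyde
Product: 30 macrolactone (rings A and B closed), via alkenylchromium dichloride 28 (not isolated), via macrocyclic chromium alkoxide 29 (not isolated)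
Conditions: CrCl2 (10 equiv), NiCl2 (1 mol% relative to CrCl2), degassed DMSO/THF (3:1), slow addition of 27 to 0.003 M, rt; then 40 °C; aqueous sodium serinate work-up
Reagents that add atoms: none
Why: Zerovalent nickel inserts into the C5–I bond, the alkenyl group passes with retention to trivalent chromium (28), which adds to the C6 aldehyde, and the chromium alkoxide 29 then attacks the C12 methyl ester and expels methoxide. The closest known reaction type is the intramolecular Nozaki–Hiyama–Kishi macrocyclisation of a (Z)-iodoalkene onto an aldehyde, combined with the in-flask lactonisation known from chromium 2-(alkoxycarbonyl)allylations. Ring A closes by a 10-exo-trig addition to the carbonyl and ring B by a 5-exo-trig acyl substitution. The new C6 centre is controlled by C7 and C8: Felkin–Anh attack with the C8 chain as the large group and 1,3-anti induction from the O8 acyloxy group both lead to 6R, which is also the trans-fused lactone. The step needs chemoselectivity for the aldehyde over the acrylate, the esters and the allylic silyl ethers, which organochromium reagents provide, and ring closure over oligomerisation, which high dilution and the pre-folding by the two ring-cis olefins should secure. The aldehyde is added slowly so that its epimerisable C7 centre is exposed only briefly.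

Step 18
Reactants: 30 macrolactone
Product: 31 9,14-diol
Conditions: HF·pyridine, pyridine, THF, 0 °C → rt
Reagents that add atoms: none
Why: Fluoride cleavage of the TES and TBDPS ethers under buffered acidic conditions should free O9 and O14 without migration of the hindered O8 acyl group.

Step 19
Reactants: 31 9,14-diol
Product: 32 9-hydroxy-14-al
Conditions: TEMPO (cat.), PhI(OAc)2, CH2Cl2, rt
Reagents that add atoms: none
Why: Oxoammonium (TEMPO) oxidation is selective for the primary allylic C14 alcohol over the hindered secondary C9 alcohol and stops at the aldehyde.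

Step 20
Reactants: 32 9-hydroxy-14-al
Product: 33 target
Conditions: Ac2O, pyridine, CH2Cl2, 0 °C
Reagents that add atoms: acetic anhydride, CC(=O)OC(C)=O
Why: Pyridine-buffered acetylation of the remaining C9 hydroxyl completes the target without nucleophilic catalysis that could displace the new allylic acetate.

**Compound list**

1 | but-3-enylmagnesium bromide | C=CCC[Mg]Br | starting material
2 | propyne | CC#C | starting material
3 | but-3-enylcopper (MgBr2 complex) | C=CCC[Cu] | intermediate
4 | [(1Z)-2-methylhexa-1,5-dien-1-yl]copper | [Cu]/C=C(/C)CCC=C | intermediate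
5 | (1Z)-1-iodo-2-methylhexa-1,5-diene | I/C=C(/C)CCC=C | intermediate
6 | methyl (4S)-2,2-dimethyl-1,3-dioxolane-4-carboxylate | COC(=O)[C@@H]1COC(C)(C)O1 | starting material
7 | (4S)-2,2-dimethyl-1,3-dioxolane-4-carbaldehyde | O=C[C@@H]1COC(C)(C)O1 | intermediate
8 | (4R)-4-ethynyl-2,2-dimethyl-1,3-dioxolane | C#C[C@@H]1COC(C)(C)O1 | intermediate
9 | methyl 2-[(4R)-2,2-dimethyl-1,3-dioxolan-4-yl]prop-2-enoate | C=C(C(=O)OC)[C@@H]1COC(C)(C)O1 | intermediate
10 | methyl (2E,6Z)-2-[(4R)-2,2-dimethyl-1,3-dioxolan-4-yl]-7-iodo-6-methylhepta-2,6-dienoate | I/C=C(/C)CC/C=C(/C(=O)OC)[C@@H]1COC(C)(C)O1 | intermediate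
11 | (2Z,6Z)-2-[(4R)-2,2-dimethyl-1,3-dioxolan-4-yl]-7-iodo-6-methylhepta-2,6-dien-1-ol | I/C=C(/C)CC/C=C(/CO)[C@@H]1COC(C)(C)O1 | intermediate
12 | tert-butyl{[(2Z,6Z)-2-[(4R)-2,2-dimethyl-1,3-dioxolan-4-yl]-7-iodo-6-methylhepta-2,6-dien-1-yl]oxy}diphenylsilane | I/C=C(/C)CC/C=C(/CO[Si](c1ccccc1)(c1ccccc1)C(C)(C)C)[C@@H]1COC(C)(C)O1 | intermediate
13 | (2R,3Z,7Z)-3-{[tert-butyl(diphenyl)silyl]oxymethyl}-8-iodo-7-methylocta-3,7-diene-1,2-diol | I/C=C(/C)CC/C=C(/CO[Si](c1ccccc1)(c1ccccc1)C(C)(C)C)[C@@H](O)CO | intermediate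
14 | (2R,3Z,7Z)-3-{[tert-butyl(diphenyl)silyl]oxymethyl}-8-iodo-7-methyl-1,2-bis(triethylsilyloxy)octa-3,7-diene | I/C=C(/C)CC/C=C(/CO[Si](c1ccccc1)(c1ccccc1)C(C)(C)C)[C@@H](O[Si](CC)(CC)CC)CO[Si](CC)(CC)CC | intermediate
15 | (2R,3Z,7Z)-3-{[tert-butyl(diphenyl)silyl]oxymethyl}-8-iodo-7-methyl-2-(triethylsilyloxy)octa-3,7-dienal | I/C=C(/C)CC/C=C(/CO[Si](c1ccccc1)(c1ccccc1)C(C)(C)C)[C@@H](O[Si](CC)(CC)CC)C=O | intermediate
16 | 2-[(4-methoxyphenyl)methoxy]acetaldehyde | COc1ccc(COCC=O)cc1 | starting material
17 | methyl acrylate | C=CC(=O)OC | starting material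
18 | methyl 3-hydroxy-4-[(4-methoxyphenyl)methoxy]-2-methylidenebutanoate (racemic) | COC(=O)C(=C)C(O)COCc1ccc(OC)cc1 | intermediate
19 | methyl (2Z)-2-(bromomethyl)-4-[(4-methoxyphenyl)methoxy]but-2-enoate | COC(=O)/C(CBr)=C/COCc1ccc(OC)cc1 | intermediate
20 | {(2Z)-2-(methoxycarbonyl)-4-[(4-methoxyphenyl)methoxy]but-2-en-1-yl}indium dibromide (simplest formulation of the allylindium species) | COC(=O)/C(C[In](Br)Br)=C/COCc1ccc(OC)cc1 | intermediate
21 | methyl (3S,4S,5R,6Z,10Z)-6-{[tert-butyl(diphenyl)silyl]oxymethyl}-4-hydroxy-11-iodo-3-{[(4-methoxyphenyl)methoxy]methyl}-10-methyl-2-methylidene-5-(triethylsilyloxy)undeca-6,10-dienoate | I/C=C(/C)CC/C=C(/CO[Si](c1ccccc1)(c1ccccc1)C(C)(C)C)[C@@H](O[Si](CC)(CC)CC)[C@@H](O)[C@@H](C(=C)C(=O)OC)COCc1ccc(OC)cc1 | intermediate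
22 | (2S)-2-hydroxy-2-methylbutanoic acid | OC(=O)[C@](C)(CC)O | starting material
23 | (2S)-2-acetoxy-2-methylbutanoic acid | OC(=O)[C@](C)(CC)OC(C)=O | intermediate
24 | (2S)-2-acetoxy-2-methylbutanoyl chloride | ClC(=O)[C@](C)(CC)OC(C)=O | intermediate
25 | methyl (3S,4S,5R,6Z,10Z)-4-{[(2S)-2-acetoxy-2-methylbutanoyl]oxy}-6-{[tert-butyl(diphenyl)silyl]oxymethyl}-11-iodo-3-{[(4-methoxyphenyl)methoxy]methyl}-10-methyl-2-methylidene-5-(triethylsilyloxy)undeca-6,10-dienoate | I/C=C(/C)CC/C=C(/CO[Si](c1ccccc1)(c1ccccc1)C(C)(C)C)[C@@H](O[Si](CC)(CC)CC)[C@@H](OC(=O)[C@](C)(CC)OC(C)=O)[C@@H](C(=C)C(=O)OC)COCc1ccc(OC)cc1 | intermediate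
26 | methyl (3S,4S,5R,6Z,10Z)-4-{[(2S)-2-acetoxy-2-methylbutanoyl]oxy}-6-{[tert-butyl(diphenyl)silyl]oxymethyl}-3-(hydroxymethyl)-11-iodo-10-methyl-2-methylidene-5-(triethylsilyloxy)undeca-6,10-dienoate | I/C=C(/C)CC/C=C(/CO[Si](c1ccccc1)(c1ccccc1)C(C)(C)C)[C@@H](O[Si](CC)(CC)CC)[C@@H](OC(=O)[C@](C)(CC)OC(C)=O)[C@@H](C(=C)C(=O)OC)CO | intermediate
27 | methyl (3R,4S,5R,6Z,10Z)-4-{[(2S)-2-acetoxy-2-methylbutanoyl]oxy}-6-{[tert-butyl(diphenyl)silyl]oxymethyl}-3-formyl-11-iodo-10-methyl-2-methylidene-5-(triethylsilyloxy)undeca-6,10-dienoate | I/C=C(/C)CC/C=C(/CO[Si](c1ccccc1)(c1ccccc1)C(C)(C)C)[C@@H](O[Si](CC)(CC)CC)[C@@H](OC(=O)[C@](C)(CC)OC(C)=O)[C@@H](C(=C)C(=O)OC)C=O | intermediate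
28 | alkenylchromium dichloride from 27 (CrCl2 in place of iodine at C5; all else as in 27) | Cl[Cr](Cl)/C=C(/C)CC/C=C(/CO[Si](c1ccccc1)(c1ccccc1)C(C)(C)C)[C@@H](O[Si](CC)(CC)CC)[C@@H](OC(=O)[C@](C)(CC)OC(C)=O)[C@@H](C(=C)C(=O)OC)C=O | intermediate
29 | macrocyclic chromium alkoxide (ring A closed, new C6 centre R, O6 bound to CrCl2, C12 methyl ester still open; C7–C9 as in 27) | Cl[Cr](Cl)O[C@@H]1/C=C(/C)CC/C=C(/CO[Si](c2ccccc2)(c2ccccc2)C(C)(C)C)[C@@H](O[Si](CC)(CC)CC)[C@@H](OC(=O)[C@](C)(CC)OC(C)=O)[C@H]1C(=C)C(=O)OC | intermediate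
30 | (1(10)Z,4Z,6R,7S,8S,9R)-8-{[(2S)-2-acetoxy-2-methylbutanoyl]oxy}-14-[tert-butyl(diphenyl)silyl]oxy-9-(triethylsilyloxy)germacra-1(10),4,11(13)-trien-12,6-olide | C=C1C(=O)O[C@@H]2/C=C(/C)CC/C=C(/CO[Si](c3ccccc3)(c3ccccc3)C(C)(C)C)[C@@H](O[Si](CC)(CC)CC)[C@@H](OC(=O)[C@](C)(CC)OC(C)=O)[C@@H]12 | intermediate
31 | (1(10)Z,4Z,6R,7S,8S,9R)-8-{[(2S)-2-acetoxy-2-methylbutanoyl]oxy}-9,14-dihydroxygermacra-1(10),4,11(13)-trien-12,6-olide | C=C1C(=O)O[C@@H]2/C=C(/C)CC/C=C(/CO)[C@@H](O)[C@@H](OC(=O)[C@](C)(CC)OC(C)=O)[C@@H]12 | intermediate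
32 | (1(10)E,4Z,6R,7S,8S,9R)-8-{[(2S)-2-acetoxy-2-methylbutanoyl]oxy}-9-hydroxy-14-oxogermacra-1(10),4,11(13)-trien-12,6-olide | C=C1C(=O)O[C@@H]2/C=C(/C)CC/C=C(/C=O)[C@@H](O)[C@@H](OC(=O)[C@](C)(CC)OC(C)=O)[C@@H]12 | intermediate
33 | (1(10)E,4Z,6R,7S,8S,9R)-9-acetoxy-8-{[(2S)-2-acetoxy-2-methylbutanoyl]oxy}-14-oxogermacra-1(10),4,11(13)-trien-12,6-olide (CNP0499875.1) | C=C1C(=O)O[C@@H]2/C=C(/C)CC/C=C(/C=O)[C@@H](OC(C)=O)[C@@H](OC(=O)[C@](C)(CC)OC(C)=O)[C@@H]12 | target

**Step count and risks**

Total step count: 20. Longest linear sequence: 16 steps (6 → 33 through steps 2–9, 12 and 14–20).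

Steps most likely to fail:

1. Step 17 (ring closure with lactonisation). The alkenylchromium may add to the wrong face of the C6 aldehyde, or the ring may close so slowly that C7 epimerises; in the first case a cis-fused 6-epi lactone would form irreversibly. The fallback moves control of C6 from the addition to a ketone reduction. Setting out from 27, the ring is closed under chromium-catalytic conditions (CrCl2 cat., NiCl2 cat., manganese powder, TMSCl, THF/DMF), which trap the C6 alkoxide as its silyl ether and so switch the lactonisation off. This gives the macrocyclic C6 trimethylsilyl ether F1 as a mixture of C6 epimers. F1 is oxidised directly under Swern conditions, which cleave a secondary trimethylsilyl ether much faster than the secondary triethylsilyl ether, to the macrocyclic C6 enone F2. F2 is reduced under reagent control (Corey–Bakshi–Shibata reduction with catecholborane, or Luche reduction with NaBH4/CeCl3 as the substrate-controlled option) to the (6R)-allylic alcohol F3. F3 lactonises with PPTS in CH2Cl2 and comes back to the route at 30.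

2. Step 4 (cross-metathesis). The hindered 1,1-disubstituted acrylate may convert poorly, or the chain may end up cis to the ester. The fallback uses a ring to enforce the geometry. Setting out from 9, aqueous CF3CO2H removes the acetonide and the primary alcohol lactonises to (4R)-4-hydroxy-3-methylideneoxolan-2-one F4. Cross-metathesis of F4 with 5 (same catalyst) should give the (E)-alkylidene lactone F5, since the cyclic acrylate is less hindered and the ring keeps the chain trans to the carbonyl. DIBAL-H opens F5 to the triol F6, and acetonide formation on the terminal 1,2-diol (2,2-dimethoxypropane, PPTS) comes back to the route at 11.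

3. Step 12 (allylation). Simple (syn/anti) or Felkin–Anh selectivity may be insufficient when two centres are set at once, and the TES ether may be lost in the aqueous medium. The fallback replaces the Barbier reaction by an allylboration in an anhydrous medium. Setting out from 19, palladium-catalysed borylation (B2pin2, Pd2(dba)3, toluene, 50 °C) should give the allylboronate F7 with the olefin geometry retained. Thermal allylboration of 15 with F7 (toluene, 60 °C) passes through a closed Zimmerman–Traxler chair, which should translate that geometry into the C6/O8 syn relationship with Felkin–Anh facial control. Aqueous NaHCO3 work-up of the borate comes back to the route at 21.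

Further compounds
F1 | step 17 | macrocyclic C6 trimethylsilyl ether (ring A closed, both C6 epimers, C12 methyl ester open; other groups as in 29) | C[Si](C)(C)OC1/C=C(/C)CC/C=C(/CO[Si](c2ccccc2)(c2ccccc2)C(C)(C)C)[C@@H](O[Si](CC)(CC)CC)[C@@H](OC(=O)[C@](C)(CC)OC(C)=O)[C@H]1C(=C)C(=O)OC
F2 | step 17 | macrocyclic C6 enone (C6 ketone conjugated with C4=C5, C12 methyl ester open; other groups as in 29) | O=C1/C=C(/C)CC/C=C(/CO[Si](c2ccccc2)(c2ccccc2)C(C)(C)C)[C@@H](O[Si](CC)(CC)CC)[C@@H](OC(=O)[C@](C)(CC)OC(C)=O)[C@H]1C(=C)C(=O)OC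
F3 | step 17 | macrocyclic (6R)-allylic alcohol (free hydroxy methyl ester corresponding to 29) | O[C@@H]1/C=C(/C)CC/C=C(/CO[Si](c2ccccc2)(c2ccccc2)C(C)(C)C)[C@@H](O[Si](CC)(CC)CC)[C@@H](OC(=O)[C@](C)(CC)OC(C)=O)[C@H]1C(=C)C(=O)OC
F4 | step 4 | (4R)-4-hydroxy-3-methylideneoxolan-2-one | O[C@H]1COC(=O)C1=C
F5 | step 4 | (3E,4R)-4-hydroxy-3-[(4Z)-5-iodo-4-methylpent-4-en-1-ylidene]oxolan-2-one | O[C@H]1COC(=O)/C1=C/CC/C(C)=C\I
F6 | step 4 | (2R,3Z,7Z)-3-(hydroxymethyl)-8-iodo-7-methylocta-3,7-diene-1,2-diol | I/C=C(/C)CC/C=C(/CO)[C@@H](O)CO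
F7 | step 12 | methyl (2E)-4-[(4-methoxyphenyl)methoxy]-2-[(4,4,5,5-tetramethyl-1,3,2-dioxaborolan-2-yl)methyl]but-2-enoate | COC(=O)/C(CB1OC(C)(C)C(C)(C)O1)=C/COCc1ccc(OC)cc1
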